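**Strategy.** The six-membered quinone ring is disconnected to a squaric acid-derived cyclobutenone. Its ring atoms C1(=O), C2 (indole A) and C3 (oxygen, carried as OMe) with C4(=O) come from the four-membered ring, and the C5(indole B)=C6(prenyl) pair comes from one alkenyl substituent. The key step exploits exactly this: the indole A and oxygen-bearing carbons sit side by side between the two carbonyls, opposite the C5=C6 pair. Heating the 4-alkenyl-4-hydroxycyclobutenone opens it to a dienylketene that closes the C1–C6 bond and gives the hexasubstituted hydroquinone in one operation. The precursor carries N-Boc on indole A, which removes the acidic N–H and weakens its donor effect, and N-TIPS on indole B.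

Key step: step 10

Remark on the chemistry: a free N–H on indole A (or its lithium salt) next to the cyclobutenedione would consume the vinyllithium and push electron density into the very carbonyl that has to be attacked, so it is masked as the Boc carbamate until the last step. Compounds 19 and 21 are racemic, their single stereocentres vanish in step 10, and the target is achiral. The side-chain alkene keeps one geometry throughout (Z in 18, E in 19, by change of priorities only). Compounds 1, 2, 4, 7, 12 and 14 are assumed to be purchased.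

**Step 1**
Reactants: 1 9-borabicyclo[3.3.1]nonane (9-BBN, 0.5 M in THF); 2 3-methylbuta-1,2-diene
Product: 3 9-(3-methylbut-2-en-1-yl)-9-borabicyclo[3.3.1]nonane (B-prenyl-9-BBN), used as its THF solution
Conditions: THF, 0 °C → rt
Reagents that add atoms: none
Why: Hydroboration of the 1,1-disubstituted allene by the bulky dialkylborane should place boron on the unsubstituted terminal carbon and hydrogen on the central carbon, giving the allylic (prenyl) borane directly.

**Step 2**
Reactants: 4 1H-indole; 3 B-prenyl-9-BBN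
Product: 6 2-(2-methylbut-3-en-2-yl)-1H-indole, via 3-chloro-1H-indole 5 (not isolated)
Conditions: NCS, CH2Cl2, 0 °C; then Et3N, 3 (THF), 0 °C → rt; aq NaOH
Reagents that add atoms: none
Why: Electrophilic C3 chlorination followed by allylboration of the C2=N bond of the indolenine tautomer through a six-membered transition state (allylic transposition puts the quaternary carbon on C2) and loss of HCl to re-aromatise, the known reverse prenylation of 3-chloroindoles with prenyl-9-BBN.

**Step 3**
Reactants: 7 squaric acid (3,4-dihydroxycyclobut-3-ene-1,2-dione)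
Product: 8 3,4-dichlorocyclobut-3-ene-1,2-dione (squaric acid dichloride)
Conditions: (COCl)2, cat. DMF, CH2Cl2, reflux
Reagents that add atoms: oxalyl chloride ClC(=O)C(=O)Cl
Why: Vilsmeier-type chlorodehydroxylation of the two vinylogous carboxylic acid groups is the standard preparation of this dichloride.

**Step 4**
Reactants: 6 2-(2-methylbut-3-en-2-yl)-1H-indole; 8 squaric acid dichloride
Product: 10 3-methoxy-4-[2-(2-methylbut-3-en-2-yl)-1H-indol-3-yl]cyclobut-3-ene-1,2-dione, via chloro(indolyl)cyclobutenedione 9 (not isolated)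
Conditions: CH2Cl2, 0 °C → rt; then MeOH, 50 °C
Reagents that add atoms: methanol CO
Why: Uncatalysed Friedel–Crafts-type addition–elimination of the nucleophilic indole C3 on the vinylogous acid chloride, then alcoholysis of the second vinylogous acid chloride to the methyl ester, with the first substitution deactivating the ring toward a second arylation.

**Step 5**
Reactants: 10 3-methoxy-4-[2-(2-methylbut-3-en-2-yl)-1H-indol-3-yl]cyclobut-3-ene-1,2-dione
Product: 11 tert-butyl 3-(2-methoxy-3,4-dioxocyclobut-1-en-1-yl)-2-(2-methylbut-3-en-2-yl)-1H-indole-1-carboxylate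
Conditions: Boc2O, DMAP, MeCN, rt → 40 °C
Reagents that add atoms: di-tert-butyl dicarbonate CC(C)(C)OC(=O)OC(=O)OC(C)(C)C
Why: DMAP-catalysed N-acylation of the acidified N–H of a 3-acylindole-type vinylogous amide should install the carbamate, which removes the acidic proton and reduces donation from indole A into the carbonyl that must stay electrophilic in step 9.

**Step 6**
Reactants: 12 5-methylhex-4-enoic acid
Product: 13 N-methoxy-N,5-dimethylhex-4-enamide
Conditions: CDI, CH2Cl2, rt; then MeNHOMe·HCl, rt
Reagents that add atoms: N,O-dimethylhydroxylamine hydrochloride CNOC.Cl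
Why: Weinreb amide formation through the acyl imidazole runs under neutral conditions that leave the trisubstituted alkene untouched.

**Step 7**
Reactants: 14 3-bromo-1-(triisopropylsilyl)-1H-indole; 13 N-methoxy-N,5-dimethylhex-4-enamide
Product: 16 5-methyl-1-[1-(triisopropylsilyl)-1H-indol-3-yl]hex-4-en-1-one, via 3-lithio-1-(triisopropylsilyl)indole 15 (not isolated)
Conditions: t-BuLi (2 equiv), THF, −78 °C; then 13, −78 → 0 °C; aq NH4Cl
Reagents that add atoms: none
Why: Bromine–lithium exchange gives the 3-lithioindole, which the bulky N-silyl group keeps from migrating to C2, and its addition to the Weinreb amide stops at the chelated tetrahedral intermediate so that the ketone is released only on work-up.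

**Step 8**
Reactants: 16 5-methyl-1-[1-(triisopropylsilyl)-1H-indol-3-yl]hex-4-en-1-one
Product: 17 N'-[(1E)-5-methyl-1-[1-(triisopropylsilyl)-1H-indol-3-yl]hex-4-en-1-ylidene]-2,4,6-tri(propan-2-yl)benzenesulfonohydrazide
Conditions: 2,4,6-triisopropylbenzenesulfonohydrazide, cat. PPTS, 4 Å MS, THF, rt
Reagents that add atoms: 2,4,6-triisopropylbenzenesulfonohydrazide CC(C)c1cc(C(C)C)c(S(=O)(=O)NN)c(C(C)C)c1
Why: Acid-catalysed condensation should give the sulfonylhydrazone as the E isomer (sulfonamide nitrogen anti to the indole), which places the N–H syn to the only α-CH2 group as the Shapiro reaction requires.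

**Step 9**
Reactants: 17 trisylhydrazone; 11 N-Boc indole A methoxycyclobutenedione
Product: 19 4-hydroxy-3-methoxy-2-[1-(tert-butoxycarbonyl)-2-(2-methylbut-3-en-2-yl)indol-3-yl]-4-[(1E)-5-methyl-1-(1-triisopropylsilylindol-3-yl)hexa-1,4-dien-1-yl]cyclobut-2-en-1-one (racemic), via vinyllithium 18 (not isolated)
Conditions: n-BuLi (2.05 equiv per 17), THF, −78 → 0 °C; then 11, THF, −78 °C; aq NH4Cl, −78 °C
Reagents that add atoms: none
Why: The Shapiro reaction (the hydrazone dianion loses sulfinate and N2) should give the vinyllithium with lithium trans to the CH2 group, which adds with retention in a 1,2-fashion to the ketone-like carbonyl next to C–OMe of 11, the other carbonyl being a vinylogous ester shielded by the twisted N-Boc indole A, and the new carbinol centre forms as a racemate that step 10 destroys.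

**Step 10**
Reactants: 19 4-alkenyl-4-hydroxycyclobutenone
Product: 22 2-[1-(tert-butoxycarbonyl)-2-(2-methylbut-3-en-2-yl)indol-3-yl]-3-methoxy-6-(3-methylbut-2-en-1-yl)-5-[1-(triisopropylsilyl)indol-3-yl]benzene-1,4-diol, via dienylketene 20 (not isolated), via cyclohexadienone 21 (not isolated)
Conditions: toluene (degassed), 110 °C, Ar
Reagents that add atoms: none
Why: Heating should break the C1–C4 bond of the cyclobutenone in a conrotatory 4π electrocyclic opening to the dienylketene 20, whose ketene carbon and alkene terminus then join in a thermal disrotatory 6π electrocyclisation to the cyclohexadienone 21, which enolises to the aromatic hydroquinone 22. The closest known reaction type is the Moore ring expansion of squarate-derived 4-alkenyl-4-hydroxycyclobutenones to hydroquinones. The six-membered carbocycle is closed by this 6π electrocyclisation, which forms the bond between the former C1 (the future C=O beside indole A) and the CH that carries the prenyl CH2. No stereocentre survives, because the sp3 CH of 21 is planarised on tautomerisation and the carbinol carbon of 19 becomes sp2. The step needs torquoselectivity, which is secured because the 4-hydroxyl donor rotates outward and so turns the alkenyl group inward, cis to the ketene, while the E alkene leaves only hydrogen on the inside of the closing triene. Regiochemistry needs no control here, since all six substituents were fixed by the site of addition in step 9.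

**Step 11**
Reactants: 22 hydroquinone
Product: 23 2-[1-(tert-butoxycarbonyl)-2-(2-methylbut-3-en-2-yl)indol-3-yl]-3-methoxy-6-(3-methylbut-2-en-1-yl)-5-[1-(triisopropylsilyl)indol-3-yl]cyclohexa-2,5-diene-1,4-dione
Conditions: Ag2O, Et2O, rt
Reagents that add atoms: none
Why: Two-electron oxidation of an electron-rich hydroquinone to the para-quinone with Ag2O is mild enough to leave both indoles and both olefins alone.

**Step 12**
Reactants: 23 protected methoxyquinone
Product: 25 3-hydroxy-5-(1H-indol-3-yl)-2-[2-(2-methylbut-3-en-2-yl)-1H-indol-3-yl]-6-(3-methylbut-2-en-1-yl)cyclohexa-2,5-diene-1,4-dione (target), via N-desilylated methoxyquinone 24 (not isolated)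
Conditions: Bu4NF, THF, 0 °C; then 2 M aq NaOH, MeOH, 50 °C; 1 M HCl
Reagents that add atoms: sodium hydroxide [Na+].[OH-]
Why: Fluoride-induced N-desilylation is followed by hydroxide cleavage of the indole carbamate and addition–elimination of hydroxide at the vinylogous ester carbon (saponification of a methoxyquinone), and acidification returns the hydroxyquinone.

**Compound list**
1 | 9-borabicyclo[3.3.1]nonane (9-BBN) | B1C2CCCC1CCC2 | starting material
2 | 3-methylbuta-1,2-diene | CC(C)=C=C | starting material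
3 | 9-(3-methylbut-2-en-1-yl)-9-borabicyclo[3.3.1]nonane | CC(C)=CCB1C2CCCC1CCC2 | intermediate
4 | 1H-indole | c1ccc2[nH]ccc2c1 | starting material
5 | 3-chloro-1H-indole (not isolated) | Clc1c[nH]c2ccccc12 | intermediate
6 | 2-(2-methylbut-3-en-2-yl)-1H-indole | C=CC(C)(C)c1cc2ccccc2[nH]1 | intermediate
7 | squaric acid | O=C1C(O)=C(O)C1=O | starting material
8 | 3,4-dichlorocyclobut-3-ene-1,2-dione | O=C1C(Cl)=C(Cl)C1=O | intermediate
9 | 3-chloro-4-[2-(2-methylbut-3-en-2-yl)-1H-indol-3-yl]cyclobut-3-ene-1,2-dione (not isolated) | O=C1C(=O)C(Cl)=C1c1c(C(C)(C)C=C)[nH]c2ccccc12 | intermediate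
10 | 3-methoxy-4-[2-(2-methylbut-3-en-2-yl)-1H-indol-3-yl]cyclobut-3-ene-1,2-dione | O=C1C(=O)C(OC)=C1c1c(C(C)(C)C=C)[nH]c2ccccc12 | intermediate
11 | tert-butyl 3-(2-methoxy-3,4-dioxocyclobut-1-en-1-yl)-2-(2-methylbut-3-en-2-yl)-1H-indole-1-carboxylate | O=C1C(=O)C(OC)=C1c1c(C(C)(C)C=C)n(C(=O)OC(C)(C)C)c2ccccc12 | intermediate
12 | 5-methylhex-4-enoic acid | CC(C)=CCCC(=O)O | starting material
13 | N-methoxy-N,5-dimethylhex-4-enamide | CC(C)=CCCC(=O)N(C)OC | intermediate
14 | 3-bromo-1-(triisopropylsilyl)-1H-indole | Brc1cn([Si](C(C)C)(C(C)C)C(C)C)c2ccccc12 | starting material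
15 | 3-lithio-1-(triisopropylsilyl)-1H-indole (not isolated) | [Li]c1cn([Si](C(C)C)(C(C)C)C(C)C)c2ccccc12 | intermediate
16 | 5-methyl-1-[1-(triisopropylsilyl)-1H-indol-3-yl]hex-4-en-1-one | CC(C)=CCCC(=O)c1cn([Si](C(C)C)(C(C)C)C(C)C)c2ccccc12 | intermediate
17 | N'-[(1E)-5-methyl-1-[1-(triisopropylsilyl)-1H-indol-3-yl]hex-4-en-1-ylidene]-2,4,6-tri(propan-2-yl)benzenesulfonohydrazide | CC(C)=CCC/C(=N\NS(=O)(=O)c1c(C(C)C)cc(C(C)C)cc1C(C)C)c1cn([Si](C(C)C)(C(C)C)C(C)C)c2ccccc12 | intermediate
18 | (1Z)-5-methyl-1-[1-(triisopropylsilyl)indol-3-yl]hexa-1,4-dien-1-yllithium, Li trans to CH2 (not isolated) | [Li]/C(=C/CC=C(C)C)c1cn([Si](C(C)C)(C(C)C)C(C)C)c2ccccc12 | intermediate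
19 | 4-hydroxy-3-methoxy-2-[1-(tert-butoxycarbonyl)-2-(2-methylbut-3-en-2-yl)indol-3-yl]-4-[(1E)-5-methyl-1-(1-triisopropylsilylindol-3-yl)hexa-1,4-dien-1-yl]cyclobut-2-en-1-one, racemic | O=C1C(c2c(C(C)(C)C=C)n(C(=O)OC(C)(C)C)c3ccccc23)=C(OC)C1(O)/C(c2cn([Si](C(C)C)(C(C)C)C(C)C)c3ccccc23)=C/CC=C(C)C | intermediate
20 | (3Z,5E)-2-[1-(tert-butoxycarbonyl)-2-(2-methylbut-3-en-2-yl)indol-3-yl]-4-hydroxy-3-methoxy-9-methyl-5-[1-(triisopropylsilyl)indol-3-yl]deca-1,3,5,8-tetraen-1-one, the dienylketene (not isolated) | O=C=C(c1c(C(C)(C)C=C)n(C(=O)OC(C)(C)C)c2ccccc12)/C(OC)=C(O)\C(c1cn([Si](C(C)C)(C(C)C)C(C)C)c2ccccc12)=C\CC=C(C)C | intermediate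
21 | 2-[1-(tert-butoxycarbonyl)-2-(2-methylbut-3-en-2-yl)indol-3-yl]-4-hydroxy-3-methoxy-6-(3-methylbut-2-en-1-yl)-5-[1-(triisopropylsilyl)indol-3-yl]cyclohexa-2,4-dien-1-one, racemic (not isolated) | O=C1C(c2c(C(C)(C)C=C)n(C(=O)OC(C)(C)C)c3ccccc23)=C(OC)C(O)=C(c2cn([Si](C(C)C)(C(C)C)C(C)C)c3ccccc23)C1CC=C(C)C | intermediate
22 | 2-[1-(tert-butoxycarbonyl)-2-(2-methylbut-3-en-2-yl)indol-3-yl]-3-methoxy-6-(3-methylbut-2-en-1-yl)-5-[1-(triisopropylsilyl)indol-3-yl]benzene-1,4-diol | Oc1c(CC=C(C)C)c(c2cn([Si](C(C)C)(C(C)C)C(C)C)c3ccccc23)c(O)c(OC)c1c1c(C(C)(C)C=C)n(C(=O)OC(C)(C)C)c2ccccc12 | intermediate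
23 | 2-[1-(tert-butoxycarbonyl)-2-(2-methylbut-3-en-2-yl)indol-3-yl]-3-methoxy-6-(3-methylbut-2-en-1-yl)-5-[1-(triisopropylsilyl)indol-3-yl]cyclohexa-2,5-diene-1,4-dione | O=C1C(CC=C(C)C)=C(c2cn([Si](C(C)C)(C(C)C)C(C)C)c3ccccc23)C(=O)C(OC)=C1c1c(C(C)(C)C=C)n(C(=O)OC(C)(C)C)c2ccccc12 | intermediate
24 | 2-[1-(tert-butoxycarbonyl)-2-(2-methylbut-3-en-2-yl)indol-3-yl]-5-(1H-indol-3-yl)-3-methoxy-6-(3-methylbut-2-en-1-yl)cyclohexa-2,5-diene-1,4-dione (not isolated) | O=C1C(CC=C(C)C)=C(c2c[nH]c3ccccc23)C(=O)C(OC)=C1c1c(C(C)(C)C=C)n(C(=O)OC(C)(C)C)c2ccccc12 | intermediate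
25 | 3-hydroxy-5-(1H-indol-3-yl)-2-[2-(2-methylbut-3-en-2-yl)-1H-indol-3-yl]-6-(3-methylbut-2-en-1-yl)cyclohexa-2,5-diene-1,4-dione | C=CC(C)(C)c1[nH]c2ccccc2c1C1=C(O)C(=O)C(c2c[nH]c3ccccc23)=C(CC=C(C)C)C1=O | target

**Step count.** Total: 12 steps. Longest linear sequence: 8 steps (1, 2, 4, 5, 9, 10, 11, 12).

**Steps most likely to fail**

Step 9. The dianion may form incompletely, so that butyllithium survives and attacks 11. The vinyllithium may also be protonated at its doubly allylic CH2 while the mixture is warmed to expel N2. Fallback: the vinyllithium is generated by halogen–lithium exchange at −78 °C instead of by hydrazone fragmentation. Setting out from 16, hydrazine hydrate and Et3N in hot EtOH should give the N-unsubstituted hydrazone F1. I2 and 1,1,3,3-tetramethylguanidine in THF (Barton vinyl iodide synthesis) should then give 3-[(1E)-1-iodo-5-methylhexa-1,4-dien-1-yl]-1-(triisopropylsilyl)indole F2 together with its (1Z) isomer F3, and the two are separated on silica. Treating F2 with t-BuLi (2 equiv) in THF at −78 °C should give 18 with retention, and addition to 11 as before brings the route back at 19. This path also bypasses step 8.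

Step 10. The hydroxyl may rotate inward, or ring closure may be slow enough for the free hydroxyl to add to the ketene (lactonisation). The hydroquinone may also be oxidised or degraded during prolonged heating. Fallback: the hydroxyl is capped before thermolysis, so that no O–H can trap the ketene and a silyloxy donor governs the ring opening. Setting out from 19, N-(trimethylsilyl)imidazole in CH2Cl2 should give the 4-(trimethylsilyloxy)cyclobutenone F4. Heating in toluene should give the mono-silylated hydroquinone F5 by the same ring expansion. Brief treatment with dilute HCl in THF should cleave the aryl silyl ether, and the route comes back at 22.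

Step 5. N-acylation may stall at a nitrogen flanked by the tert-alkyl group and C7–H, and the nucleophilic catalyst may attack the vinylogous ester instead. Fallback: the carbamate is installed on the simple indole, where forcing conditions are tolerated, and the squarate is attached afterwards by organolithium addition. Setting out from 6, NaH and Boc2O in DMF should give tert-butyl 2-(2-methylbut-3-en-2-yl)indole-1-carboxylate F6. NBS in THF at 0 °C should give the 3-bromo derivative F7. t-BuLi (2 equiv) at −78 °C should give the 3-lithio compound F8, which cannot migrate because C2 is blocked. Addition to commercial dimethyl squarate should give the 4-hydroxy-2,3-dimethoxy-4-indolylcyclobutenone F9. Trifluoroacetic anhydride, then aqueous NaHCO3, should effect the 1,3-carbonyl transposition with loss of methanol, and the route comes back at 11, bypassing steps 3 to 5.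

**Further compounds**
F1 | step 9 | (E)-[5-methyl-1-[1-(triisopropylsilyl)-1H-indol-3-yl]hex-4-en-1-ylidene]hydrazine | CC(C)=CCC/C(=N\N)c1cn([Si](C(C)C)(C(C)C)C(C)C)c2ccccc12
F2 | step 9 | 3-[(1E)-1-iodo-5-methylhexa-1,4-dien-1-yl]-1-(triisopropylsilyl)-1H-indole | I/C(=C/CC=C(C)C)c1cn([Si](C(C)C)(C(C)C)C(C)C)c2ccccc12
F3 | step 9 | 3-[(1Z)-1-iodo-5-methylhexa-1,4-dien-1-yl]-1-(triisopropylsilyl)-1H-indole | I/C(=C\CC=C(C)C)c1cn([Si](C(C)C)(C(C)C)C(C)C)c2ccccc12
F4 | step 10 | 3-methoxy-2-[1-(tert-butoxycarbonyl)-2-(2-methylbut-3-en-2-yl)indol-3-yl]-4-[(1E)-5-methyl-1-(1-triisopropylsilylindol-3-yl)hexa-1,4-dien-1-yl]-4-(trimethylsilyloxy)cyclobut-2-en-1-one, racemic | O=C1C(c2c(C(C)(C)C=C)n(C(=O)OC(C)(C)C)c3ccccc23)=C(OC)C1(O[Si](C)(C)C)/C(c2cn([Si](C(C)C)(C(C)C)C(C)C)c3ccccc23)=C/CC=C(C)C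
F5 | step 10 | 2-[1-(tert-butoxycarbonyl)-2-(2-methylbut-3-en-2-yl)indol-3-yl]-3-methoxy-6-(3-methylbut-2-en-1-yl)-5-[1-(triisopropylsilyl)indol-3-yl]-4-(trimethylsilyloxy)phenol | Oc1c(CC=C(C)C)c(c2cn([Si](C(C)C)(C(C)C)C(C)C)c3ccccc23)c(O[Si](C)(C)C)c(OC)c1c1c(C(C)(C)C=C)n(C(=O)OC(C)(C)C)c2ccccc12
F6 | step 5 | tert-butyl 2-(2-methylbut-3-en-2-yl)-1H-indole-1-carboxylate | C=CC(C)(C)c1cc2ccccc2n1C(=O)OC(C)(C)C
F7 | step 5 | tert-butyl 3-bromo-2-(2-methylbut-3-en-2-yl)-1H-indole-1-carboxylate | C=CC(C)(C)c1c(Br)c2ccccc2n1C(=O)OC(C)(C)C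
F8 | step 5 | tert-butyl 3-lithio-2-(2-methylbut-3-en-2-yl)-1H-indole-1-carboxylate | C=CC(C)(C)c1c([Li])c2ccccc2n1C(=O)OC(C)(C)C
F9 | step 5 | tert-butyl 3-(1-hydroxy-2,3-dimethoxy-4-oxocyclobut-2-en-1-yl)-2-(2-methylbut-3-en-2-yl)-1H-indole-1-carboxylate, racemic | COC1=C(OC)C(O)(c2c(C(C)(C)C=C)n(C(=O)OC(C)(C)C)c3ccccc23)C1=O
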